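**Retrosynthetic overview**

- The target is opened at C8–C12 and C13–C14: the last step is a ring expansion of a 1‑ethynylcyclobutanol (1,2‑shift of the chain‑bearing ring carbon onto the alkyne) to a 2‑methylidenecyclopentanone, trapped in the same flask by the enol silane of heptan‑2‑one.
- The ethynylcyclobutanol already carries the (Z)‑heptenoic acid chain: Wittig reaction (C5=C6) of a lactol, from reduction of a lactone, from ethynyl addition to a cis‑fused keto lactone.
- The keto lactone comes from 3‑oxocyclobutyl bromoacetate by a catalytic desymmetrising ring closure (C7–C8 bond, sets C8 and C9), and that ester from 3‑hydroxycyclobutanone and bromoacetyl bromide.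
- Ring order: cyclobutane (bought), fused γ‑lactone (step 4), lactone opened (steps 6–7), cyclopentanone formed last (step 8).

Assumption: 3‑hydroxycyclobutan‑1‑one is bought; positions are named by prostaglandin numbering (C1 acid carbon, C8 to C12 ring carbons, C20 end of the lower chain).

**Route**

Step 1
Reactants: 1 5‑bromopentanoic acid
Product: 2 (4‑carboxybutyl)triphenylphosphonium bromide
Conditions: PPh3, MeCN, reflux
Reagents that add atoms: triphenylphosphine, c1ccc(cc1)P(c1ccccc1)c1ccccc1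
Why: SN2 quaternisation of the phosphine by the primary bromide (phosphonium salt formation) is clean and makes no stereocentre.

Step 2
Reactants: 3 heptan‑2‑one
Product: 5 2‑(trimethylsilyloxy)hept‑1‑ene, via lithium enolate 4 (not isolated)
Conditions: LiN(i‑Pr)2, THF, −78 °C; then Me3SiCl, −78 °C to rt
Reagents that add atoms: chlorotrimethylsilane, C[Si](C)(C)Cl
Why: Kinetic deprotonation of the methyl ketone by the hindered amide gives the less substituted enolate, which is O‑silylated (kinetic silyl enol ether formation); no stereocentre.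

Step 3
Reactants: 6 3‑hydroxycyclobutan‑1‑one; 7 bromoacetyl bromide
Product: 8 3‑oxocyclobutyl 2‑bromoacetate
Conditions: NaHCO3, MeCN, 0 °C
Reagents that add atoms: none
Why: O‑acylation of the secondary alcohol by the acid bromide over solid bicarbonate (esterification) leaves the ketone untouched and gives a prochiral ester with a mirror plane.

Step 4
Reactants: 8 3‑oxocyclobutyl 2‑bromoacetate
Product: 9 (1S,5S)‑2‑oxabicyclo[3.2.0]heptane‑3,6‑dione
Conditions: 9‑amino(9‑deoxy)epi‑quinine (20 mol%), CF3CO2H (40 mol%), NaOAc (1.5 equiv), toluene, 0 °C to rt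
Reagents that add atoms: none
Why: Proposed new method: the chiral primary amine condenses with the prochiral cyclobutanone to give two diastereomeric enamines (one toward each enantiotopic CH2) that interconvert through the iminium ion, and the faster one closes by 5‑exo‑tet SN2 attack of the enamine carbon on the tethered CH2Br, which forms the C4–C5 bond and, because the ester oxygen is fixed on C1, can only give the cis‑fused lactone, so C1 and C5 are set together (any β‑elimination to the cyclobutenone iminium ion and bromoacetate should be returned by oxa‑Michael re‑addition before the same closure); the closest known reactions are the amine‑catalysed intramolecular α‑alkylation of halo aldehydes and the cinchona‑amine‑catalysed α‑alkylation of cyclic ketones with activated bromides.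

Step 5
Reactants: 9 (1S,5S)‑2‑oxabicyclo[3.2.0]heptane‑3,6‑dione; 10 ethynylmagnesium bromide
Product: 11 (1S,5S,6R)‑6‑ethynyl‑6‑hydroxy‑2‑oxabicyclo[3.2.0]heptan‑3‑one
Conditions: HC≡CMgBr (1.3 equiv), THF, −78 °C; aq. NH4Cl
Reagents that add atoms: none
Why: Grignard 1,2‑addition to the strained, very electrophilic cyclobutanone outruns enolisation and lactone attack at −78 °C and comes from the convex face; the new carbinol centre becomes sp2 in step 8, so its sense does not matter.

Step 6
Reactants: 11 (1S,5S,6R)‑6‑ethynyl‑6‑hydroxy‑2‑oxabicyclo[3.2.0]heptan‑3‑one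
Product: 12 (1S,5S,6R)‑6‑ethynyl‑2‑oxabicyclo[3.2.0]heptane‑3,6‑diol (both epimers at C3)
Conditions: i‑Bu2AlH (2.3 equiv), CH2Cl2, −78 °C; aq. potassium sodium tartrate
Reagents that add atoms: none
Why: Partial reduction of the γ‑lactone to the lactol (the tetrahedral aluminate is stable at −78 °C) after deprotonation of the tertiary alcohol; the ring stereocentres are untouched.

Step 7
Reactants: 12 (1S,5S,6R)‑6‑ethynyl‑2‑oxabicyclo[3.2.0]heptane‑3,6‑diol; 2 (4‑carboxybutyl)triphenylphosphonium bromide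
Product: 14 (5Z)‑7‑[(1S,2R,4S)‑2‑ethynyl‑2,4‑dihydroxycyclobutyl]hept‑5‑enoic acid, via ylide 13 (not isolated)
Conditions: 2 (4 equiv), KN(SiMe3)2 (8 equiv), THF, 0 °C; then 12, −78 °C to rt; aq. citric acid
Reagents that add atoms: none
Why: Wittig olefination of the lactol (through its hydroxy aldehyde form) by the salt‑free unstabilised ylide gives the Z‑alkene under kinetic control, the classic prostaglandin upper‑chain installation; the ring stereocentres are untouched.

Step 8
Reactants: 14 (5Z)‑7‑[(1S,2R,4S)‑2‑ethynyl‑2,4‑dihydroxycyclobutyl]hept‑5‑enoic acid; 5 2‑(trimethylsilyloxy)hept‑1‑ene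
Product: 17 (5Z)‑7‑[(1R,2R,5S)‑5‑hydroxy‑3‑oxo‑2‑(3‑oxooctyl)cyclopentyl]hept‑5‑enoic acid, via methylidene ketone 15 (not isolated), via silyl enol ether 16 (not isolated)
Conditions: [(4‑CF3C6H4)3P]AuCl (2 mol%), AgSbF6 (2 mol%), CH2Cl2, rt; then 5 (4 equiv), Me3SiOTf (10 mol%), −78 °C; aq. citric acid, THF, 0 °C; then KOAc (0.2 equiv), MeOH, rt
Reagents that add atoms: none
Why: Gold‑catalysed ring expansion of the 1‑alkynylcyclobutanol (the alkyne is π‑activated, the more substituted ring carbon C8 shifts from C11 to C12 with retention, then protodeauration) gives the 2‑methylidenecyclopentanone, which is trapped by Mukaiyama–Michael addition of 5 at the exocyclic carbon (5 also silylates the OH and CO2H groups); hydrolysis and KOAc equilibration put the C12 chain trans to the C8 chain (thermodynamic control next to the ketone), while C8 and C9 from step 4 are carried through unchanged.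

**Compound list**

1 | 5‑bromopentanoic acid | OC(=O)CCCCBr | starting material
2 | (4‑carboxybutyl)triphenylphosphonium bromide | [Br-].OC(=O)CCCC[P+](c1ccccc1)(c1ccccc1)c1ccccc1 | intermediate
3 | heptan‑2‑one | CCCCCC(C)=O | starting material
4 | lithium hept‑1‑en‑2‑olate | [Li+].[O-]C(=C)CCCCC | intermediate
5 | 2‑(trimethylsilyloxy)hept‑1‑ene | CCCCCC(=C)O[Si](C)(C)C | intermediate
6 | 3‑hydroxycyclobutan‑1‑one | O=C1CC(O)C1 | starting material
7 | bromoacetyl bromide | BrCC(Br)=O | starting material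
8 | 3‑oxocyclobutyl 2‑bromoacetate | O=C1CC(OC(=O)CBr)C1 | intermediate
9 | (1S,5S)‑2‑oxabicyclo[3.2.0]heptane‑3,6‑dione | O=C1C[C@H](OC(=O)C2)[C@@H]12 | intermediate
10 | ethynylmagnesium bromide | C#C[Mg]Br | starting material
11 | (1S,5S,6R)‑6‑ethynyl‑6‑hydroxy‑2‑oxabicyclo[3.2.0]heptan‑3‑one | C#C[C@@]1(O)C[C@H](OC(=O)C2)[C@@H]12 | intermediate
12 | (1S,5S,6R)‑6‑ethynyl‑2‑oxabicyclo[3.2.0]heptane‑3,6‑diol (C3 epimers) | C#C[C@@]1(O)C[C@H](OC(O)C2)[C@@H]12 | intermediate
13 | potassium 5‑(triphenylphosphoranylidene)pentanoate | [K+].[O-]C(=O)CCCC=P(c1ccccc1)(c1ccccc1)c1ccccc1 | intermediate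
14 | (5Z)‑7‑[(1S,2R,4S)‑2‑ethynyl‑2,4‑dihydroxycyclobutyl]hept‑5‑enoic acid | C#C[C@@]1(O)C[C@H](O)[C@@H]1C/C=C\CCCC(=O)O | intermediate
15 | (5Z)‑7‑[(1R,5S)‑5‑hydroxy‑2‑methylidene‑3‑oxocyclopentyl]hept‑5‑enoic acid | C=C1C(=O)C[C@H](O)[C@@H]1C/C=C\CCCC(=O)O | intermediate
16 | trimethylsilyl (5Z)‑7‑[(1R,5S)‑2‑(3‑oxooctyl)‑3,5‑bis(trimethylsilyloxy)cyclopent‑2‑en‑1‑yl]hept‑5‑enoate | CCCCCC(=O)CCC1=C(O[Si](C)(C)C)C[C@H](O[Si](C)(C)C)[C@@H]1C/C=C\CCCC(=O)O[Si](C)(C)C | intermediate
17 | (5Z)‑7‑[(1R,2R,5S)‑5‑hydroxy‑3‑oxo‑2‑(3‑oxooctyl)cyclopentyl]hept‑5‑enoic acid (13,14‑dihydro‑15‑keto‑PGD2) | CCCCCC(=O)CC[C@H]1C(=O)C[C@H](O)[C@@H]1C/C=C\CCCC(=O)O | target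

**Step count and risks**

Total steps: 8. Longest linear sequence: 6 (steps 3 to 8); steps 1 and 2 make the two chain reagents.

Step 4 (the new ring closure) is the most likely to fail. The catalyst may be alkylated by the bromoacetate, β‑elimination may win, or the ee may be low; if only the sense is wrong, the quinidine‑derived pseudo‑enantiomer of the amine is used. The fallback uses known chemistry from 6 to 9. Silylation of 6 (t‑BuMe2SiCl, imidazole) gives 3‑[tert‑butyl(dimethyl)silyl]oxycyclobutan‑1‑one F1. Enantioselective deprotonation of this prochiral ketone with lithium (R,R)‑bis(1‑phenylethyl)amide and Me3SiCl (or the mirror‑image amide, whichever selects the required CH2) gives the silyl enol ether tert‑butyl(dimethyl){[(1S)‑3‑(trimethylsilyloxy)cyclobut‑2‑en‑1‑yl]oxy}silane F2. MeLi releases the lithium enolate lithium (3S)‑3‑[tert‑butyl(dimethyl)silyl]oxycyclobut‑1‑en‑1‑olate F3, which is alkylated anti to the silyloxy group by tert‑butyl bromoacetate to the trans keto ester tert‑butyl 2‑[(1R,2S)‑2‑[tert‑butyl(dimethyl)silyl]oxy‑4‑oxocyclobutyl]acetate F4. CF3CO2H then removes the tert‑butyl ester and the silyl ether; the carbon next to the ketone epimerises through the enol, and only the cis hydroxy acid can close, giving 9.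

Step 5 may fail if the Grignard reagent enolises 9 and expels the lactone carboxylate by β‑elimination. The fallback goes from 9 to 11 without a basic nucleophile. CrCl2 and (iodoethynyl)trimethylsilane in THF (Nozaki–Hiyama‑type addition of an alkynylchromium species) give (1S,5S,6R)‑6‑hydroxy‑6‑[2‑(trimethylsilyl)ethynyl]‑2‑oxabicyclo[3.2.0]heptan‑3‑one F5, and Bu4NF buffered with AcOH removes the silyl group to give 11.

Step 8 may fail because the free acid and alcohol interfere with the gold catalyst or the Michael addition, because the β‑hydroxy ketone dehydrates, or because the C12 epimer ratio stays poor. The fallback changes the order and runs from 12 to 17, with the acid chain put on last. Methylenation of 12 with Ph3P=CH2 gives (1R,2S,3S)‑1‑ethynyl‑2‑(prop‑2‑en‑1‑yl)cyclobutane‑1,3‑diol F6. The same gold catalyst converts it to (3R,4S)‑4‑hydroxy‑2‑methylidene‑3‑(prop‑2‑en‑1‑yl)cyclopentan‑1‑one F7, and 5 with Me3SiOTf gives 1‑[(4S,5R)‑5‑(prop‑2‑en‑1‑yl)‑2,4‑bis(trimethylsilyloxy)cyclopent‑1‑en‑1‑yl]octan‑3‑one F8. Hydrolysis and KOAc equilibration give (2R,3R,4S)‑4‑hydroxy‑2‑(3‑oxooctyl)‑3‑(prop‑2‑en‑1‑yl)cyclopentan‑1‑one F9. Z‑selective cross‑metathesis of F9 with hex‑5‑enoic acid then gives 17. The catalyst is the cyclometalated ruthenium nitrate complex Ru(NO3)(=CH‑C6H4‑2‑O‑i‑Pr)(L), where L is the C–H‑activated 1‑(1‑adamantyl)‑3‑(2,6‑diisopropylphenyl)imidazolidin‑2‑ylidene.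

Further compounds
F1 | step 4 | 3‑[tert‑butyl(dimethyl)silyl]oxycyclobutan‑1‑one | CC(C)(C)[Si](C)(C)OC1CC(=O)C1
F2 | step 4 | tert‑butyl(dimethyl){[(1S)‑3‑(trimethylsilyloxy)cyclobut‑2‑en‑1‑yl]oxy}silane | C[Si](C)(C)OC1=C[C@@H](O[Si](C)(C)C(C)(C)C)C1
F3 | step 4 | lithium (3S)‑3‑[tert‑butyl(dimethyl)silyl]oxycyclobut‑1‑en‑1‑olate | [Li+].[O-]C1=C[C@@H](O[Si](C)(C)C(C)(C)C)C1
F4 | step 4 | tert‑butyl 2‑[(1R,2S)‑2‑[tert‑butyl(dimethyl)silyl]oxy‑4‑oxocyclobutyl]acetate | O=C1C[C@H](O[Si](C)(C)C(C)(C)C)[C@H]1CC(=O)OC(C)(C)C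
F5 | step 5 | (1S,5S,6R)‑6‑hydroxy‑6‑[2‑(trimethylsilyl)ethynyl]‑2‑oxabicyclo[3.2.0]heptan‑3‑one | C[Si](C)(C)C#C[C@@]1(O)C[C@H](OC(=O)C2)[C@@H]12
F6 | step 8 | (1R,2S,3S)‑1‑ethynyl‑2‑(prop‑2‑en‑1‑yl)cyclobutane‑1,3‑diol | C#C[C@@]1(O)C[C@H](O)[C@@H]1CC=C
F7 | step 8 | (3R,4S)‑4‑hydroxy‑2‑methylidene‑3‑(prop‑2‑en‑1‑yl)cyclopentan‑1‑one | C=C1C(=O)C[C@H](O)[C@@H]1CC=C
F8 | step 8 | 1‑[(4S,5R)‑5‑(prop‑2‑en‑1‑yl)‑2,4‑bis(trimethylsilyloxy)cyclopent‑1‑en‑1‑yl]octan‑3‑one | CCCCCC(=O)CCC1=C(O[Si](C)(C)C)C[C@H](O[Si](C)(C)C)[C@@H]1CC=C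
F9 | step 8 | (2R,3R,4S)‑4‑hydroxy‑2‑(3‑oxooctyl)‑3‑(prop‑2‑en‑1‑yl)cyclopentan‑1‑one | CCCCCC(=O)CC[C@H]1C(=O)C[C@H](O)[C@@H]1CC=C
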